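Remark on the chemistry: rotation about the two C–O bonds of the tri-ortho-substituted diaryl ether is taken to be fast at room temperature, so the target is treated as one achiral compound.

## Analysis of the target

The target 23 consists of two benzene rings joined only through one ether oxygen; there is no ring fusion, no chain and no stereocentre, so the problem is entirely one of substitution pattern. Ring A is numbered C1 (OCH3), C2 (H), C3 (isopropyl), C4 (ether oxygen), C5 (H), C6 (CH3), and ring B C1′ (ether oxygen), C2′ (CH3), C3′ (OCH3), C4′ (H), C5′ (isopropyl), C6′ (OH). Both halves carry the pattern of 4-methoxythymol (6): ring A is that phenol arylated on oxygen and ring B is the same phenol oxygenated at its free ortho carbon, so the target is formally a C–O dimer. The sensitive function is the free C6′ hydroxyl, which sits para to OCH3 on a pentasubstituted, very electron-rich ring and is easily oxidised towards a quinone; it is carried as a methoxymethyl (MOM) ether and released last, and the three oxygens of ring B must stay distinct throughout. The difficulty lies at the ether oxygen: it is flanked by the C2′ methyl group and the C6′ oxygen on one side and by the C3 isopropyl group on the other, and both rings are electron-rich, which is a poor case for joining this oxygen to a preformed ring A by aryl–oxygen coupling. The strategy rests on the pattern of ring A: the ether oxygen on C4 is para to the C1 oxygen, the alkyl groups sit on C3 and C6, and C2 and C5 are unsubstituted. C2–C3–C4–C5 can therefore be a butadiene carrying the aryloxy and isopropyl groups on its inner carbons, and C1–C6 a methyl-substituted acetylenic ketone whose acetyl group stands in for the C1 oxygen; the crowded C4–O bond is then made as an ester bond and not by arylation.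

## Retrosynthetic reasoning

The free phenol of 23 is uncovered last from its MOM ether 22. No skeletal bond is cut; the gain is that every oxidising and basic step before it meets a fully etherified ring B.

The C1–OCH3 group of 22 is traced back to the phenol 21, its acetate 20 and the aryl methyl ketone 19. This cuts the C1–O bond and puts a C1–acyl bond in its place, which is what a cycloaddition can deliver. The forward Baeyer–Villiger oxidation has to move the aryl group and not the methyl group, and the aryloxy oxygen para to C1 makes the aryl group the better migrating group.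

The benzene ring of 19 is taken back to the 1,4-cyclohexadiene 18 by adding two hydrogens at C2 and C5. The forward step is a dehydrogenation that removes hydrogen only from these two CH2 groups and leaves the C4–O bond, which sits on an sp2 carbon, untouched.

Ring A of 18 is cut at C1–C2 and C5–C6, the two bonds that end on the unsubstituted ring carbons. This gives the 2-aryloxy-3-isopropylbutadiene 16, whose two termini are both CH2 groups, and pent-3-yn-2-one (17), which is commercial and already carries the C6 methyl group and the latent C1 oxygen. The cut is made here and not at C3–C4 or C4–O because it moves the hindered ether bond out of the ring-forming event. The forward Diels–Alder reaction has to place the acetyl group para to the aryloxy group.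

The enol ether carbon–carbon double bond of 16 (C4=C5) is traced to the carbonyl group of the aryl ester 15. The C4–O bond of the target thereby becomes an ester C–O bond, made by acylating the phenol 10 with the acid 13 through its chloride 14. Acylation is much less sensitive to two ortho substituents than arylation, and the forward methylenation only has to convert an ester carbonyl without disturbing the conjugated alkene.

The acid 13 is taken back through the enal 12 to 3-methylbutanal (11). One carbon (the future C2) is added by α-methylenation and the aldehyde is oxidised; the isopropyl group of ring A comes in intact.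

The C1′–O bond of 10 is cut back to a C–H bond of the MOM ether 7, itself made from the phenol 6. The MOM oxygen is the strongest directing group on the ring and C1′–H is the only hydrogen ortho to it, so lithiation, borylation and oxidation place the third oxygen without isomers, and the two neighbouring oxygens are born differentiated (free OH next to O–MOM).

Phenol 6 is traced to the aryl bromide 3, the methyl ether 2 and carvacrol (1). Carvacrol supplies ring B with its methyl and isopropyl groups in place; its own oxygen becomes C3′–OCH3 and the bromine introduced para to it marks the future C6′ oxygen. Bromide 3 is also ring A with a leaving group on C4, which is kept in reserve.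

## Alternatives that were turned down

Alternative 1: Ring A is taken as an aryne between C3 and C4, so that the O–C4 bond and a carbon substituent on C3 are cut together. In the forward key step a fluoride source desilylates the silyl triflate A2 (4-methoxy-5-methyl-2-(trimethylsilyl)phenyl trifluoromethanesulfonate), the phenoxide released from the ring B carbonate A1 (methyl 3-isopropyl-5-methoxy-2-(methoxymethoxy)-6-methylphenyl carbonate) adds to the aryne, and the resulting aryl anion takes a methoxycarbonyl group from a second molecule of A1 to give the benzoate A3 (methyl 2-[3-isopropyl-5-methoxy-2-(methoxymethoxy)-6-methylphenoxy]-5-methoxy-4-methylbenzoate). The ester of A3 would then become the isopropyl group by double addition of a methyl Grignard reagent and ionic deoxygenation.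
- For it: it is convergent, it makes the hindered ether without a metal catalyst, and it needs only about three steps after the key step. On step count and convergence it is stronger than the chosen route.
- Against it: the two substituents of the aryne are both remote from the triple bond, so nothing distorts it, and addition at C4 or at C3 is nearly unbiased. The two ethers that result differ only by exchange of OCH3 and CH3 and would be hard to separate.
- Against it: the aryl anion must also attack a carbonate carbonyl screened by a 2,6-disubstituted aryloxy group, in competition with simple protonation, and A2 itself needs several steps.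
- In its place the chosen route offers a regiochemical bias that comes from a first-order electronic effect (an oxygen donor on the diene) and a C–O bond made by acylation.

Alternative 2: Ring B is built instead of ring A, by cutting C3′–C4′; ring A enters as the intact phenol 6, attached to a four-membered ring. In the forward key step the cyclobutenone A4 (3-(2-isopropyl-4-methoxy-5-methylphenoxy)-4-(methoxymethoxy)-2-methyl-4-(3-methylbut-1-en-2-yl)cyclobut-2-en-1-one, racemic) is heated. Electrocyclic opening gives a dienylketene, six-electron closure joins the ketene carbon to the alkene terminus, and tautomerisation gives the phenol A5 (3-(2-isopropyl-4-methoxy-5-methylphenoxy)-5-isopropyl-4-(methoxymethoxy)-2-methylphenol). O-Methylation and MOM removal would follow.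
- For it: every substituent of ring B is placed by connectivity, and the C3′ and C6′ oxygens emerge differentiated. On regiochemical certainty it is stronger than the chosen route.
- Against it: reaching A4 needs addition–elimination of the hindered phenol 6 on a squaric acid derivative, two successive organometallic additions and protection of a crowded tertiary cyclobutenol. That is a long run of strained, heat- and moisture-sensitive intermediates before the key step, and the total is no shorter.
- In its place the chosen route offers bench-stable aromatic intermediates up to ester 15, terpenoid feedstock for ring B, and only two sensitive compounds (16 and 18).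

Alternative 3: Ring A is cut at C4–C5 and C2–C3, a Robinson annulation. In the forward key step the alkoxide-derived enolate of the aryloxy ketone A6 (1-[3-isopropyl-5-methoxy-2-(methoxymethoxy)-6-methylphenoxy]-3-methylbutan-2-one, from phenol 10) adds to the enone A7 (3-methylbut-3-en-2-one), and aldol condensation closes the cyclohexenone A8 (4-[3-isopropyl-5-methoxy-2-(methoxymethoxy)-6-methylphenoxy]-3-isopropyl-6-methylcyclohex-2-en-1-one, racemic). Dehydrogenation to phenol 21, methylation and deprotection would follow.
- For it: the reagents are the cheapest of all, ring A has no orientation problem, the C1 oxygen arrives as the ketone so no Baeyer–Villiger step is needed, and the sequence after 10 is two to three steps shorter. On these points it is stronger than the chosen route.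
- Against it: in A8 the aryloxy group sits on an sp3 carbon (C4) allylic to the enone with hydrogens on C5. Loss of phenol 10 by elimination already gives an aromatic ring (carvacrol, 1) without any oxidant, whereas the wanted aromatisation must remove two hydrogens and keep the C4–O bond. Base, acid, heat and metal catalysts all favour the elimination.
- Against it: the aldol closure must attack an isopropyl ketone next to a tertiary aryloxy carbon, and A7 polymerises readily under alkoxide.
- In its place the chosen route keeps the C4–O bond on an sp2 carbon from diene 16 onward, so the ether cannot be eliminated and aromatisation is a plain loss of two hydrogens.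

Key step: step 10

## Route

Step 1
Reactants: 1 carvacrol (5-isopropyl-2-methylphenol)
Product: 2 4-isopropyl-2-methoxy-1-methylbenzene (carvacrol methyl ether)
Conditions: MeI, K2CO3, acetone, reflux
Reagents that add atoms: iodomethane, CI
Why: Williamson O-methylation of the potassium phenoxide; the phenol is the only acidic site.

Step 2
Reactants: 2 4-isopropyl-2-methoxy-1-methylbenzene
Product: 3 1-bromo-2-isopropyl-4-methoxy-5-methylbenzene
Conditions: NBS, MeCN, 0 °C → rt
Reagents that add atoms: N-bromosuccinimide, O=C1CCC(=O)N1Br
Why: Electrophilic aromatic bromination directed para by the methoxy group; the single hydrogen ortho to OCH3 lies between OCH3 and the isopropyl group and is shielded. The brominated carbon is the future C6′.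

Step 3
Reactants: 3 1-bromo-2-isopropyl-4-methoxy-5-methylbenzene
Product: 6 2-isopropyl-4-methoxy-5-methylphenol (4-methoxythymol), via aryllithium 4 (not isolated), via dimethyl arylboronate 5 (not isolated)
Conditions: n-BuLi, THF, −78 °C; B(OMe)3, −78 °C → rt; 30% H2O2, aq. NaOH, 0 °C → rt
Reagents that add atoms: hydrogen peroxide, OO (oxygen of 6); n-butyllithium, [Li]CCCC (Li of 4 only); trimethyl borate, COB(OC)OC (boron group of 5 only)
Why: Bromine–lithium exchange, borylation and boronate oxidation with 1,2-shift of the aryl group from boron to oxygen; this ipso-hydroxylation puts the oxygen exactly where the bromine was.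

Step 4
Reactants: 6 2-isopropyl-4-methoxy-5-methylphenol
Product: 7 1-isopropyl-5-methoxy-2-(methoxymethoxy)-4-methylbenzene
Conditions: NaH, MOMCl, THF/DMF, 0 °C → rt
Reagents that add atoms: chloromethyl methyl ether, COCCl
Why: Williamson alkylation of the sodium phenoxide; the MOM ether protects the future free phenol and is the directing group for the next step.

Step 5
Reactants: 7 1-isopropyl-5-methoxy-2-(methoxymethoxy)-4-methylbenzene
Product: 10 3-isopropyl-5-methoxy-2-(methoxymethoxy)-6-methylphenol, via aryllithium 8 (not isolated), via dimethyl arylboronate 9 (not isolated)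
Conditions: n-BuLi, TMEDA, THF, −20 → 0 °C; B(OMe)3, −78 °C → rt; 30% H2O2, aq. NaOH, 0 °C
Reagents that add atoms: hydrogen peroxide, OO (oxygen of 10); n-butyllithium, [Li]CCCC (Li of 8 only); trimethyl borate, COB(OC)OC (boron group of 9 only)
Why: Directed ortho-metalation: the MOM ether chelates the base and C1′–H is the only hydrogen ortho to it, while the hydrogen next to OCH3 is shielded by the isopropyl group. Borylation and oxidation then proceed as in step 3 and leave a free hydroxyl beside the protected one.

Step 6
Reactants: 11 3-methylbutanal
Product: 12 3-methyl-2-methylenebutanal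
Conditions: 37% aq. CH2O, pyrrolidine (10 mol %), propionic acid (10 mol %), i-PrOH, 45 °C
Reagents that add atoms: formaldehyde, C=O
Why: Amine-catalysed α-methylenation (Mannich condensation followed by β-elimination of the amine); the enamine of the aldehyde attacks the iminium ion of formaldehyde and only the α-CH2 group can give the conjugated enal.

Step 7
Reactants: 12 3-methyl-2-methylenebutanal
Product: 13 3-methyl-2-methylenebutanoic acid
Conditions: NaClO2, NaH2PO4, 2-methyl-2-butene, t-BuOH/H2O, 0 °C → rt
Reagents that add atoms: sodium chlorite NaClO2, [Na+].[O-]Cl=O
Why: Pinnick oxidation; chlorous acid oxidises the conjugated aldehyde to the acid and leaves the 1,1-disubstituted alkene alone, with 2-methyl-2-butene removing the hypochlorous acid.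

Step 8
Reactants: 13 3-methyl-2-methylenebutanoic acid; 10 3-isopropyl-5-methoxy-2-(methoxymethoxy)-6-methylphenol
Product: 15 3-isopropyl-5-methoxy-2-(methoxymethoxy)-6-methylphenyl 3-methyl-2-methylenebutanoate, via acid chloride 14 (not isolated)
Conditions: (COCl)2, DMF (cat.), CH2Cl2, 0 °C → rt; solution added to 10, Et3N, DMAP (cat.), CH2Cl2, 0 °C → rt
Reagents that add atoms: oxalyl chloride, O=C(Cl)C(=O)Cl (chlorine of 14 only; no atoms in 15)
Why: Acyl chloride formation followed by DMAP-catalysed O-acylation (nucleophilic acyl substitution); acylation tolerates the two ortho substituents of the phenol, and the α-isopropyl group disfavours polymerisation and conjugate addition. This step makes the O–C4 bond of the target.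

Step 9
Reactants: 15 3-isopropyl-5-methoxy-2-(methoxymethoxy)-6-methylphenyl 3-methyl-2-methylenebutanoate
Product: 16 1-isopropyl-3-(3-isopropylbuta-1,3-dien-2-yloxy)-5-methoxy-2-(methoxymethoxy)-4-methylbenzene
Conditions: Cp2TiMe2, toluene/THF, 65 °C, dark; filtration through basic Al2O3
Reagents that add atoms: dimethyltitanocene Cp2TiMe2, C[Ti](C)(C1C=CC=C1)C1C=CC=C1
Why: Petasis methylenation: thermolysis of Cp2TiMe2 gives Cp2Ti=CH2, which adds (2+2) to the ester carbonyl and cycloreverts to the enol ether and a titanium oxo species. Aryl esters and conjugated esters are both established substrates, and the neutral conditions spare the MOM ether and the acid-labile diene.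

Step 10
Reactants: 16 1-isopropyl-3-(3-isopropylbuta-1,3-dien-2-yloxy)-5-methoxy-2-(methoxymethoxy)-4-methylbenzene; 17 pent-3-yn-2-one
Product: 18 1-{4-[3-isopropyl-5-methoxy-2-(methoxymethoxy)-6-methylphenoxy]-5-isopropyl-2-methylcyclohexa-1,4-dien-1-yl}ethanone
Conditions: 17 (3 equiv), BHT (cat.), toluene, sealed tube, 130 °C
Reagents that add atoms: none
Why: Concerted but asynchronous thermal (4+2) cycloaddition (Diels–Alder reaction) between the HOMO of the oxygen-substituted diene and the LUMO of the ynone; the closest known type is the cycloaddition of 2-alkoxy- and 2-silyloxybuta-1,3-dienes with acetylenic ketones and esters. Ring A is closed by intermolecular (4+2) annulation in which the diene supplies C2–C5 and the alkyne C1 and C6, the new bonds being C1–C2 and C5–C6. No stereocentre is formed, since the product has only sp2 carbons and two CH2 groups in the ring. The selectivity needed is regiochemical: the oxygen lone pair enlarges the HOMO coefficient on the CH2 group attached to C4 (this is C5), which bonds ahead to the β-carbon of the ynone (C6, bearing CH3), so the acetyl group lands on C1, para to the ether oxygen. The isopropyl group on C3 pushes the other way but is the weaker donor, and because both diene termini are unsubstituted CH2 groups sterics do not distinguish the two orientations. The two ortho substituents of ring B twist the aryl ring out of the C–O–C plane, which leaves the oxygen p lone pair to conjugate with the diene and strengthens this bias. The alkyne dienophile leaves the ring one dehydrogenation away from the arene, and acid-free conditions with a radical inhibitor protect the enol ether and suppress oligomerisation.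

Step 11
Reactants: 18 1-{4-[3-isopropyl-5-methoxy-2-(methoxymethoxy)-6-methylphenoxy]-5-isopropyl-2-methylcyclohexa-1,4-dien-1-yl}ethanone
Product: 19 1-{4-[3-isopropyl-5-methoxy-2-(methoxymethoxy)-6-methylphenoxy]-5-isopropyl-2-methylphenyl}ethanone
Conditions: DDQ, toluene, 0 °C → rt
Reagents that add atoms: none
Why: Quinone dehydrogenation: hydride abstraction from a doubly allylic CH2 group gives a pentadienyl cation stabilised by the aryloxy oxygen, and proton loss gives the benzene ring. 1,4-Cyclohexadienes aromatise much faster than DDQ attacks benzylic C–H bonds or a MOM ether.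

Step 12
Reactants: 19 1-{4-[3-isopropyl-5-methoxy-2-(methoxymethoxy)-6-methylphenoxy]-5-isopropyl-2-methylphenyl}ethanone
Product: 20 4-[3-isopropyl-5-methoxy-2-(methoxymethoxy)-6-methylphenoxy]-5-isopropyl-2-methylphenyl acetate
Conditions: mCPBA, CH2Cl2, 0 °C → rt, dark
Reagents that add atoms: 3-chloroperoxybenzoic acid, OOC(=O)c1cccc(Cl)c1
Why: Baeyer–Villiger oxidation; in the Criegee intermediate the aryl group migrates in preference to methyl because the aryloxy oxygen para to C1 makes it electron-rich and the ortho methyl group twists the acetyl group out of conjugation. The C1–C bond is thereby replaced by C1–O at a fixed position.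

Step 13
Reactants: 20 4-[3-isopropyl-5-methoxy-2-(methoxymethoxy)-6-methylphenoxy]-5-isopropyl-2-methylphenyl acetate
Product: 22 1-isopropyl-3-(2-isopropyl-4-methoxy-5-methylphenoxy)-5-methoxy-2-(methoxymethoxy)-4-methylbenzene, via phenol 21 (not isolated)
Conditions: K2CO3, MeOH, rt; evaporation; MeI, K2CO3, DMF, rt
Reagents that add atoms: iodomethane, CI
Why: Base-catalysed transesterification of the aryl acetate with methanol, then Williamson O-methylation of the phenoxide; the C1 hydroxyl is the only free one because C6′–O is still a MOM ether.

Step 14
Reactants: 22 1-isopropyl-3-(2-isopropyl-4-methoxy-5-methylphenoxy)-5-methoxy-2-(methoxymethoxy)-4-methylbenzene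
Product: 23 6-isopropyl-2-(2-isopropyl-4-methoxy-5-methylphenoxy)-4-methoxy-3-methylphenol (CNP0271085.0)
Conditions: 2 M aq. HCl, MeOH, 45 °C, N2
Reagents that add atoms: none
Why: Acid-catalysed acetal exchange of the MOM ether with methanol; the methyl ethers and the diaryl ether are inert to these conditions, and degassed solvent protects the electron-rich phenol from air oxidation.

## Compound list

1 | carvacrol (5-isopropyl-2-methylphenol) | Cc1ccc(C(C)C)cc1O | starting material
2 | 4-isopropyl-2-methoxy-1-methylbenzene | COc1cc(C(C)C)ccc1C | intermediate
3 | 1-bromo-2-isopropyl-4-methoxy-5-methylbenzene | COc1cc(C(C)C)c(Br)cc1C | intermediate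
4 | (2-isopropyl-4-methoxy-5-methylphenyl)lithium | [Li]c1cc(C)c(OC)cc1C(C)C | intermediate (not isolated)
5 | dimethyl (2-isopropyl-4-methoxy-5-methylphenyl)boronate | COB(OC)c1cc(C)c(OC)cc1C(C)C | intermediate (not isolated)
6 | 2-isopropyl-4-methoxy-5-methylphenol (4-methoxythymol) | COc1cc(C(C)C)c(O)cc1C | intermediate
7 | 1-isopropyl-5-methoxy-2-(methoxymethoxy)-4-methylbenzene | COCOc1cc(C)c(OC)cc1C(C)C | intermediate
8 | [3-isopropyl-5-methoxy-2-(methoxymethoxy)-6-methylphenyl]lithium | [Li]c1c(C)c(OC)cc(C(C)C)c1OCOC | intermediate (not isolated)
9 | dimethyl [3-isopropyl-5-methoxy-2-(methoxymethoxy)-6-methylphenyl]boronate | COB(OC)c1c(C)c(OC)cc(C(C)C)c1OCOC | intermediate (not isolated)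
10 | 3-isopropyl-5-methoxy-2-(methoxymethoxy)-6-methylphenol | COCOc1c(O)c(C)c(OC)cc1C(C)C | intermediate
11 | 3-methylbutanal | CC(C)CC=O | starting material
12 | 3-methyl-2-methylenebutanal | C=C(C=O)C(C)C | intermediate
13 | 3-methyl-2-methylenebutanoic acid | C=C(C(=O)O)C(C)C | intermediate
14 | 3-methyl-2-methylenebutanoyl chloride | C=C(C(=O)Cl)C(C)C | intermediate (not isolated)
15 | 3-isopropyl-5-methoxy-2-(methoxymethoxy)-6-methylphenyl 3-methyl-2-methylenebutanoate | C=C(C(C)C)C(=O)Oc1c(C)c(OC)cc(C(C)C)c1OCOC | intermediate
16 | 1-isopropyl-3-(3-isopropylbuta-1,3-dien-2-yloxy)-5-methoxy-2-(methoxymethoxy)-4-methylbenzene | C=C(Oc1c(C)c(OC)cc(C(C)C)c1OCOC)C(=C)C(C)C | intermediate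
17 | pent-3-yn-2-one | CC#CC(C)=O | starting material
18 | 1-{4-[3-isopropyl-5-methoxy-2-(methoxymethoxy)-6-methylphenoxy]-5-isopropyl-2-methylcyclohexa-1,4-dien-1-yl}ethanone | CC(=O)C1=C(C)CC(Oc2c(C)c(OC)cc(C(C)C)c2OCOC)=C(C(C)C)C1 | intermediate
19 | 1-{4-[3-isopropyl-5-methoxy-2-(methoxymethoxy)-6-methylphenoxy]-5-isopropyl-2-methylphenyl}ethanone | CC(=O)c1cc(C(C)C)c(Oc2c(C)c(OC)cc(C(C)C)c2OCOC)cc1C | intermediate
20 | 4-[3-isopropyl-5-methoxy-2-(methoxymethoxy)-6-methylphenoxy]-5-isopropyl-2-methylphenyl acetate | CC(=O)Oc1cc(C(C)C)c(Oc2c(C)c(OC)cc(C(C)C)c2OCOC)cc1C | intermediate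
21 | 4-[3-isopropyl-5-methoxy-2-(methoxymethoxy)-6-methylphenoxy]-5-isopropyl-2-methylphenol | Cc1cc(Oc2c(C)c(OC)cc(C(C)C)c2OCOC)c(C(C)C)cc1O | intermediate (not isolated)
22 | 1-isopropyl-3-(2-isopropyl-4-methoxy-5-methylphenoxy)-5-methoxy-2-(methoxymethoxy)-4-methylbenzene | COc1cc(C(C)C)c(Oc2c(C)c(OC)cc(C(C)C)c2OCOC)cc1C | intermediate
23 | 6-isopropyl-2-(2-isopropyl-4-methoxy-5-methylphenoxy)-4-methoxy-3-methylphenol | COc1cc(C(C)C)c(Oc2c(C)c(OC)cc(C(C)C)c2O)cc1C | target

## Step count and risk

Total step count: 14. Longest linear sequence: 12 steps (steps 1–5 and 8–14, from carvacrol 1); the acid branch (steps 6 and 7) joins at step 8.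

Least certain steps:

**Step 10 (key step).** Two processes threaten it. The first is reversal of the orientation of addition, because the isopropyl group on the diene opposes the aryloxy group and an aryloxy oxygen is a weaker donor than an alkoxy oxygen. The second is thermal oligomerisation of the diene before the β-substituted, only moderately reactive alkyne has added. Fallback: the cycloaddition is abandoned and the two rings are joined by aryl–oxygen cross-coupling of phenol 10 with aryl bromide 3, both already on the route (Pd(OAc)2, 2-(di-tert-butylphosphino)-2′,4′,6′-triisopropylbiphenyl, K3PO4, toluene, 100 °C; or CuI, picolinic acid, K3PO4, DMSO, 90 °C). This gives the MOM-protected diaryl ether directly and comes back to the route at 22. The coupling is kept as the reserve and not the main line because both partners are electron-rich and three ortho substituents surround the new bond.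

**Step 9.** The titanium methylidene may also engage the conjugated alkene of 15 (titanacyclobutane formation and degradation), and the enol ether diene may hydrolyse or oligomerise during isolation. Fallback from 10: O-alkylation with 1-bromo-3-methylbutan-2-one (K2CO3, acetone, reflux) should give 1-[3-isopropyl-5-methoxy-2-(methoxymethoxy)-6-methylphenoxy]-3-methylbutan-2-one F1. α-Methylenation at the OCH2 carbon (paraformaldehyde, diisopropylammonium trifluoroacetate, THF, reflux; Mannich condensation–elimination, possible only at the CH2 group) should give 2-[3-isopropyl-5-methoxy-2-(methoxymethoxy)-6-methylphenoxy]-4-methylpent-1-en-3-one F2. Wittig methylenation of the ketone (Ph3P=CH2, THF, 0 °C) then comes back to the route at 16.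

**Step 5.** Lithiation may be incomplete or misdirected (deprotonation of the ring methyl group or next to OCH3), and the electron-rich phenol may be over-oxidised in the peroxide stage. Fallback from 6: magnesium-mediated ortho-formylation (MgCl2, Et3N, paraformaldehyde, MeCN, reflux) at the only free ortho position should give 2-hydroxy-3-isopropyl-5-methoxy-6-methylbenzaldehyde F3. MOM protection (NaH, MOMCl, THF/DMF) should give 3-isopropyl-5-methoxy-2-(methoxymethoxy)-6-methylbenzaldehyde F4. Dakin-type Baeyer–Villiger oxidation (mCPBA, CH2Cl2) should give 3-isopropyl-5-methoxy-2-(methoxymethoxy)-6-methylphenyl formate F5, and methanolysis (K2CO3, MeOH) comes back to the route at 10.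

**Step 12.** Oxygen insertion into the ketone may be slow enough for the peracid to oxidise the electron-rich ring B or for the accumulating acid to cleave the MOM ether. Fallback from 16: the latent oxygen is carried as a formyl group, whose peracid oxidation is much faster. Cycloaddition of 16 with but-2-ynal (CC#CC=O) under the conditions of step 10 should give 4-[3-isopropyl-5-methoxy-2-(methoxymethoxy)-6-methylphenoxy]-5-isopropyl-2-methylcyclohexa-1,4-diene-1-carbaldehyde F6. DDQ dehydrogenation should give 4-[3-isopropyl-5-methoxy-2-(methoxymethoxy)-6-methylphenoxy]-5-isopropyl-2-methylbenzaldehyde F7. Dakin-type oxidation (mCPBA, CH2Cl2, 0 °C) should give 4-[3-isopropyl-5-methoxy-2-(methoxymethoxy)-6-methylphenoxy]-5-isopropyl-2-methylphenyl formate F8, and methanolysis (K2CO3, MeOH) comes back to the route at phenol 21, which is methylated as in the second stage of step 13.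

## Further compounds

F0 | step 10 | none | none
F1 | step 9 | 1-[3-isopropyl-5-methoxy-2-(methoxymethoxy)-6-methylphenoxy]-3-methylbutan-2-one | CC(C)C(=O)COc1c(C)c(OC)cc(C(C)C)c1OCOC
F2 | step 9 | 2-[3-isopropyl-5-methoxy-2-(methoxymethoxy)-6-methylphenoxy]-4-methylpent-1-en-3-one | C=C(Oc1c(C)c(OC)cc(C(C)C)c1OCOC)C(=O)C(C)C
F3 | step 5 | 2-hydroxy-3-isopropyl-5-methoxy-6-methylbenzaldehyde | O=Cc1c(O)c(C(C)C)cc(OC)c1C
F4 | step 5 | 3-isopropyl-5-methoxy-2-(methoxymethoxy)-6-methylbenzaldehyde | O=Cc1c(OCOC)c(C(C)C)cc(OC)c1C
F5 | step 5 | 3-isopropyl-5-methoxy-2-(methoxymethoxy)-6-methylphenyl formate | O=COc1c(OCOC)c(C(C)C)cc(OC)c1C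
F6 | step 12 | 4-[3-isopropyl-5-methoxy-2-(methoxymethoxy)-6-methylphenoxy]-5-isopropyl-2-methylcyclohexa-1,4-diene-1-carbaldehyde | O=CC1=C(C)CC(Oc2c(C)c(OC)cc(C(C)C)c2OCOC)=C(C(C)C)C1
F7 | step 12 | 4-[3-isopropyl-5-methoxy-2-(methoxymethoxy)-6-methylphenoxy]-5-isopropyl-2-methylbenzaldehyde | O=Cc1cc(C(C)C)c(Oc2c(C)c(OC)cc(C(C)C)c2OCOC)cc1C
F8 | step 12 | 4-[3-isopropyl-5-methoxy-2-(methoxymethoxy)-6-methylphenoxy]-5-isopropyl-2-methylphenyl formate | O=COc1cc(C(C)C)c(Oc2c(C)c(OC)cc(C(C)C)c2OCOC)cc1C
A1 | alternative 1 | methyl 3-isopropyl-5-methoxy-2-(methoxymethoxy)-6-methylphenyl carbonate | COC(=O)Oc1c(C)c(OC)cc(C(C)C)c1OCOC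
A2 | alternative 1 | 4-methoxy-5-methyl-2-(trimethylsilyl)phenyl trifluoromethanesulfonate | COc1cc([Si](C)(C)C)c(OS(=O)(=O)C(F)(F)F)cc1C
A3 | alternative 1 | methyl 2-[3-isopropyl-5-methoxy-2-(methoxymethoxy)-6-methylphenoxy]-5-methoxy-4-methylbenzoate | COC(=O)c1cc(OC)c(C)cc1Oc1c(C)c(OC)cc(C(C)C)c1OCOC
A4 | alternative 2 | 3-(2-isopropyl-4-methoxy-5-methylphenoxy)-4-(methoxymethoxy)-2-methyl-4-(3-methylbut-1-en-2-yl)cyclobut-2-en-1-one (racemic) | CC1=C(Oc2cc(C)c(OC)cc2C(C)C)C(OCOC)(C(=C)C(C)C)C1=O
A5 | alternative 2 | 3-(2-isopropyl-4-methoxy-5-methylphenoxy)-5-isopropyl-4-(methoxymethoxy)-2-methylphenol | COCOc1c(Oc2cc(C)c(OC)cc2C(C)C)c(C)c(O)cc1C(C)C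
A6 | alternative 3 | 1-[3-isopropyl-5-methoxy-2-(methoxymethoxy)-6-methylphenoxy]-3-methylbutan-2-one | CC(C)C(=O)COc1c(C)c(OC)cc(C(C)C)c1OCOC
A7 | alternative 3 | 3-methylbut-3-en-2-one | CC(=O)C(C)=C
A8 | alternative 3 | 4-[3-isopropyl-5-methoxy-2-(methoxymethoxy)-6-methylphenoxy]-3-isopropyl-6-methylcyclohex-2-en-1-one (racemic, one diastereomer drawn) | CC(C)C1=CC(=O)[C@H](C)C[C@@H]1Oc1c(C)c(OC)cc(C(C)C)c1OCOC
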